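**Strategy.** The route rests on disconnecting the aryl ketone bond between C8 of ring A and the chalcone carbonyl carbon. C8 is the only aromatic CH flanked by two ether oxygens, the pyran oxygen O1 and the C7 methoxy group, while C6 is shielded by a bulky C5 silyl ether. Directed lithiation should therefore occur at C8, and the aryllithium is acylated by a p-coumaric Weinreb amide, which installs the complete E-chalcone in one operation. The precursor is a fully assembled, silyl-protected 2,4-trans flavan carrying the diarylheptanoid side chain, built from an R flavanone by stereoselective C4 alkylation of its flavan-4-yl cation and a CBS reduction.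

Key step: step 11

Assumption: the S ligand in step 2 is taken to give the 2R flavanone (the face it selects with 3-substituted cyclohexenones); should the sense be opposite, the R ligand is used.

Step 1
Reactants: 1 2',6'-dihydroxy-4'-methoxyacetophenone
Product: 3 5-hydroxy-7-methoxy-4H-chromen-4-one, via enaminone 2 (not isolated)
Conditions: DMF-DMA (1.5 equiv), toluene, 90 °C; then conc. HCl, CH2Cl2, 40 °C
Reagents that add atoms: N,N-dimethylformamide dimethyl acetal (DMF-DMA), COC(OC)N(C)C
Why: Enaminone formation at the acetyl methyl group followed by acid-promoted intramolecular addition–elimination with loss of dimethylamine is the standard enaminone chromone synthesis, and the two equivalent phenols make the ring closure regiochemically unambiguous.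

Step 2
Reactants: 3 5-hydroxy-7-methoxy-4H-chromen-4-one; 4 4-hydroxyphenylboronic acid
Product: 5 (2R)-5-hydroxy-2-(4-hydroxyphenyl)-7-methoxychroman-4-one
Conditions: Pd(OCOCF3)2 (5 mol %), (S)-t-BuPyOx (6 mol %), NH4PF6 (30 mol %), H2O (5 equiv), ClCH2CH2Cl, 60 °C
Reagents that add atoms: none
Why: Asymmetric conjugate addition of an arylboronic acid to a chromone, catalysed by a cationic divalent palladium pyridine–oxazoline complex (transmetalation, enantioface-selective carbopalladation of C2=C3, protonolysis), should set C2 as R under ligand control under air- and water-tolerant conditions that carry free phenols.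

Step 3
Reactants: 5 (2R)-5-hydroxy-2-(4-hydroxyphenyl)-7-methoxychroman-4-one
Product: 6 (2R)-7-methoxy-5-(triisopropylsilyloxy)-2-[4-(triisopropylsilyloxy)phenyl]chroman-4-one
Conditions: TIPSOTf (2.4 equiv), 2,6-lutidine, CH2Cl2, 0 °C to rt
Reagents that add atoms: triisopropylsilyl trifluoromethanesulfonate (TIPSOTf), CC(C)[Si](OS(=O)(=O)C(F)(F)F)(C(C)C)C(C)C
Why: A silyl triflate with a hindered pyridine base should silylate both the free 4'-phenol and the hydrogen-bonded 5-phenol (phenol silylation) without enolising the ketone or opening the pyranone ring, so C2 is not touched.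

Step 4
Reactants: 6 (2R)-7-methoxy-5-(triisopropylsilyloxy)-2-[4-(triisopropylsilyloxy)phenyl]chroman-4-one
Product: 7 (2R,4R)-7-methoxy-5-(triisopropylsilyloxy)-2-[4-(triisopropylsilyloxy)phenyl]chroman-4-ol (2,4-cis)
Conditions: NaBH4, THF–MeOH (10:1), −20 °C to 0 °C; pH 7 buffer
Reagents that add atoms: none
Why: Borohydride reduction of the aryl ketone at low temperature holds the new oxygen as a borate, which should limit silyl migration from the C5 oxygen, and axial hydride delivery should give mainly the 2,4-cis alcohol, although the C4 configuration is irrelevant because step 6 ionises this centre.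

Step 5
Reactants: 8 (E)-4-(4-hydroxyphenyl)but-3-en-2-one
Product: 9 triisopropyl{4-[(1E)-3-(triisopropylsilyloxy)buta-1,3-dien-1-yl]phenoxy}silane
Conditions: TIPSOTf (2.3 equiv), Et3N, CH2Cl2, 0 °C to rt
Reagents that add atoms: triisopropylsilyl trifluoromethanesulfonate (TIPSOTf), CC(C)[Si](OS(=O)(=O)C(F)(F)F)(C(C)C)C(C)C
Why: Excess silyl triflate with triethylamine should silylate the phenol and convert the methyl ketone into its silyl dienol ether (silyl enol ether formation), the only enolisation direction available because the other α-carbon is vinylic.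

Step 6
Reactants: 7 (2R,4R)-7-methoxy-5-(triisopropylsilyloxy)-2-[4-(triisopropylsilyloxy)phenyl]chroman-4-ol; 9 triisopropyl{4-[(1E)-3-(triisopropylsilyloxy)buta-1,3-dien-1-yl]phenoxy}silane
Product: 10 (E)-1-{(2R,4R)-7-methoxy-5-(triisopropylsilyloxy)-2-[4-(triisopropylsilyloxy)phenyl]chroman-4-yl}-4-[4-(triisopropylsilyloxy)phenyl]but-3-en-2-one (2,4-trans)
Conditions: 9 (1.5 equiv), TMSOTf (20 mol %), CH2Cl2, −78 °C to −40 °C
Reagents that add atoms: none
Why: Lewis-acid ionisation of the benzylic alcohol gives a flavan-4-yl cation stabilised by the C5 and C7 oxygens (SN1, Mukaiyama-type alkylation of a silyl enol ether), and the dienol ether should attack through its terminal CH2 pseudo-axially on the half-chair that keeps the C2 aryl group equatorial, anti to that aryl group, to give the 2,4-trans product, which also avoids peri strain with the C5 substituent.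

Step 7
Reactants: 10 (E)-1-{(2R,4R)-7-methoxy-5-(triisopropylsilyloxy)-2-[4-(triisopropylsilyloxy)phenyl]chroman-4-yl}-4-[4-(triisopropylsilyloxy)phenyl]but-3-en-2-one
Product: 11 (2S,3E)-1-{(2R,4S)-7-methoxy-5-(triisopropylsilyloxy)-2-[4-(triisopropylsilyloxy)phenyl]chroman-4-yl}-4-[4-(triisopropylsilyloxy)phenyl]but-3-en-2-ol
Conditions: (R)-2-methyl-CBS-oxazaborolidine (20 mol %), catecholborane (1.5 equiv), toluene, −78 °C
Reagents that add atoms: none
Why: In this Corey–Bakshi–Shibata reduction the styryl group acts as the large substituent and the CH2 group as the small one, so the R catalyst should deliver hydride under catalyst control to give the S allylic alcohol independently of the remote ring stereocentres.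

Step 8
Reactants: 11 (2S,3E)-1-{(2R,4S)-7-methoxy-5-(triisopropylsilyloxy)-2-[4-(triisopropylsilyloxy)phenyl]chroman-4-yl}-4-[4-(triisopropylsilyloxy)phenyl]but-3-en-2-ol
Product: 12 (2R)-1-{(2R,4S)-7-methoxy-5-(triisopropylsilyloxy)-2-[4-(triisopropylsilyloxy)phenyl]chroman-4-yl}-4-[4-(triisopropylsilyloxy)phenyl]butan-2-ol
Conditions: H2 (3 atm), RhCl(PPh3)3 (5 mol %), benzene–EtOH, rt
Reagents that add atoms: none
Why: Homogeneous hydrogenation with RhCl(PPh3)3 should saturate the disubstituted alkene without hydrogenolysis of the allylic alcohol, the benzylic C2–O bond or the aryl silyl ethers, and the carbinol centre is untouched (its descriptor changes from S to R only through the change in priorities).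

Step 9
Reactants: 13 (E)-4-hydroxycinnamic acid (p-coumaric acid)
Product: 14 (E)-3-(4-hydroxyphenyl)-N-methoxy-N-methylprop-2-enamide
Conditions: MeNHOMe·HCl, EDC·HCl, HOBt (cat.), N-methylmorpholine, CH2Cl2–DMF, 0 °C to rt
Reagents that add atoms: N,O-dimethylhydroxylamine hydrochloride, CNOC.Cl
Why: Carbodiimide-mediated amide coupling (Weinreb amide formation) should acylate the more nucleophilic amine in preference to the free phenol and leave the E alkene intact.

Step 10
Reactants: 14 (E)-3-(4-hydroxyphenyl)-N-methoxy-N-methylprop-2-enamide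
Product: 15 (E)-N-methoxy-N-methyl-3-[4-(triisopropylsilyloxy)phenyl]prop-2-enamide
Conditions: TIPSCl, imidazole, DMF, rt
Reagents that add atoms: triisopropylsilyl chloride (TIPSCl), CC(C)[Si](Cl)(C(C)C)C(C)C
Why: Silylation of a phenol with a silyl chloride and imidazole is routine and the amide is inert to it.

Step 11
Reactants: 12 (2R)-1-{(2R,4S)-7-methoxy-5-(triisopropylsilyloxy)-2-[4-(triisopropylsilyloxy)phenyl]chroman-4-yl}-4-[4-(triisopropylsilyloxy)phenyl]butan-2-ol; 15 (E)-N-methoxy-N-methyl-3-[4-(triisopropylsilyloxy)phenyl]prop-2-enamide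
Product: 18 (E)-1-{(2R,4S)-4-[(2R)-2-hydroxy-4-(4-triisopropylsilyloxyphenyl)butyl]-7-methoxy-5-(triisopropylsilyloxy)-2-[4-(triisopropylsilyloxy)phenyl]chroman-8-yl}-3-[4-(triisopropylsilyloxy)phenyl]prop-2-en-1-one, via dilithio species 16 (not isolated), via tetrahedral adduct 17 (not isolated)
Conditions: n-BuLi (2.2 equiv), TMEDA (2.2 equiv), Et2O, 0 °C, 2 h; then 15 (1.2 equiv), THF, −78 °C to 0 °C; aq. NH4Cl
Reagents that add atoms: none
Why: The first equivalent of n-BuLi converts the secondary alcohol into its lithium alkoxide and the second removes the C8 hydrogen of ring A, the only aryl hydrogen flanked by two lithium-coordinating ether oxygens (ring oxygen O1 and the C7 methoxy group), by complex-induced proximity (directed ortho-metalation). The aryllithium then adds to the carbonyl carbon of Weinreb amide 15 to give an N-methoxy-chelated tetrahedral lithium adduct that does not collapse before work-up, so the ketone is released only after all organolithium is quenched and no second addition can occur. The closest known reaction types are the lithiation of 1,3-dialkoxybenzenes between the two oxygens and the Weinreb ketone synthesis with aryllithiums. No ring is closed and no stereocentre is formed, the E geometry of the enone is carried over from 15, and the three existing stereocentres are remote from the carbanion. The step needs C8 over C6 selectivity, secured by the bulky, non-coordinating triisopropylsilyl ether at C5 that shields C6 and by the absence of any directing group on the other silyl-protected rings, and 1,2- over 1,4-addition, secured by the hard aryllithium and the chelating amide.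

Step 12
Reactants: 18 (E)-1-{(2R,4S)-4-[(2R)-2-hydroxy-4-(4-triisopropylsilyloxyphenyl)butyl]-7-methoxy-5-(triisopropylsilyloxy)-2-[4-(triisopropylsilyloxy)phenyl]chroman-8-yl}-3-[4-(triisopropylsilyloxy)phenyl]prop-2-en-1-one
Product: 19 (E)-1-{(2R,4S)-5-hydroxy-4-[(2R)-2-hydroxy-4-(4-hydroxyphenyl)butyl]-2-(4-hydroxyphenyl)-7-methoxychroman-8-yl}-3-(4-hydroxyphenyl)prop-2-en-1-one
Conditions: TBAF (4.4 equiv), AcOH (4.4 equiv), THF, 0 °C
Reagents that add atoms: none
Why: Fluoride should cleave the four aryl silyl ethers rapidly at low temperature (fluoride desilylation), and the acetic acid buffer keeps the phenols protonated so that the enone and the benzylic ether at C2 are not exposed to strong base.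

**Compound list**

1 | 2',6'-dihydroxy-4'-methoxyacetophenone | CC(=O)c1c(O)cc(OC)cc1O | starting material
2 | (E)-1-(2,6-dihydroxy-4-methoxyphenyl)-3-(dimethylamino)prop-2-en-1-one (enaminone) | CN(C)/C=C/C(=O)c1c(O)cc(OC)cc1O | intermediate
3 | 5-hydroxy-7-methoxy-4H-chromen-4-one | COc1cc(O)c2c(c1)OC=CC2=O | intermediate
4 | 4-hydroxyphenylboronic acid | OB(O)c1ccc(O)cc1 | starting material
5 | (2R)-5-hydroxy-2-(4-hydroxyphenyl)-7-methoxychroman-4-one | COc1cc(O)c2c(c1)O[C@@H](c1ccc(O)cc1)CC2=O | intermediate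
6 | (2R)-7-methoxy-5-(triisopropylsilyloxy)-2-[4-(triisopropylsilyloxy)phenyl]chroman-4-one | COc1cc(O[Si](C(C)C)(C(C)C)C(C)C)c2c(c1)O[C@@H](c1ccc(O[Si](C(C)C)(C(C)C)C(C)C)cc1)CC2=O | intermediate
7 | (2R,4R)-7-methoxy-5-(triisopropylsilyloxy)-2-[4-(triisopropylsilyloxy)phenyl]chroman-4-ol (2,4-cis) | COc1cc(O[Si](C(C)C)(C(C)C)C(C)C)c2c(c1)O[C@@H](c1ccc(O[Si](C(C)C)(C(C)C)C(C)C)cc1)C[C@H]2O | intermediate
8 | (E)-4-(4-hydroxyphenyl)but-3-en-2-one | CC(=O)/C=C/c1ccc(O)cc1 | starting material
9 | triisopropyl{4-[(1E)-3-(triisopropylsilyloxy)buta-1,3-dien-1-yl]phenoxy}silane | C=C(O[Si](C(C)C)(C(C)C)C(C)C)/C=C/c1ccc(O[Si](C(C)C)(C(C)C)C(C)C)cc1 | intermediate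
10 | (E)-1-{(2R,4R)-7-methoxy-5-(triisopropylsilyloxy)-2-[4-(triisopropylsilyloxy)phenyl]chroman-4-yl}-4-[4-(triisopropylsilyloxy)phenyl]but-3-en-2-one (2,4-trans) | COc1cc(O[Si](C(C)C)(C(C)C)C(C)C)c2c(c1)O[C@@H](c1ccc(O[Si](C(C)C)(C(C)C)C(C)C)cc1)C[C@@H]2CC(=O)/C=C/c1ccc(O[Si](C(C)C)(C(C)C)C(C)C)cc1 | intermediate
11 | (2S,3E)-1-{(2R,4S)-7-methoxy-5-(triisopropylsilyloxy)-2-[4-(triisopropylsilyloxy)phenyl]chroman-4-yl}-4-[4-(triisopropylsilyloxy)phenyl]but-3-en-2-ol | COc1cc(O[Si](C(C)C)(C(C)C)C(C)C)c2c(c1)O[C@@H](c1ccc(O[Si](C(C)C)(C(C)C)C(C)C)cc1)C[C@@H]2C[C@H](O)/C=C/c1ccc(O[Si](C(C)C)(C(C)C)C(C)C)cc1 | intermediate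
12 | (2R)-1-{(2R,4S)-7-methoxy-5-(triisopropylsilyloxy)-2-[4-(triisopropylsilyloxy)phenyl]chroman-4-yl}-4-[4-(triisopropylsilyloxy)phenyl]butan-2-ol | COc1cc(O[Si](C(C)C)(C(C)C)C(C)C)c2c(c1)O[C@@H](c1ccc(O[Si](C(C)C)(C(C)C)C(C)C)cc1)C[C@@H]2C[C@H](O)CCc1ccc(O[Si](C(C)C)(C(C)C)C(C)C)cc1 | intermediate
13 | (E)-4-hydroxycinnamic acid (p-coumaric acid) | OC(=O)/C=C/c1ccc(O)cc1 | starting material
14 | (E)-3-(4-hydroxyphenyl)-N-methoxy-N-methylprop-2-enamide | CON(C)C(=O)/C=C/c1ccc(O)cc1 | intermediate
15 | (E)-N-methoxy-N-methyl-3-[4-(triisopropylsilyloxy)phenyl]prop-2-enamide | CON(C)C(=O)/C=C/c1ccc(O[Si](C(C)C)(C(C)C)C(C)C)cc1 | intermediate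
16 | C8-lithiated lithium alkoxide of 12 (dilithio species) | COc1cc(O[Si](C(C)C)(C(C)C)C(C)C)c2c(c1[Li])O[C@@H](c1ccc(O[Si](C(C)C)(C(C)C)C(C)C)cc1)C[C@@H]2C[C@H](O[Li])CCc1ccc(O[Si](C(C)C)(C(C)C)C(C)C)cc1 | intermediate
17 | lithium N-methoxy-N-methyl hemiaminal alkoxide from 16 and 15 (tetrahedral adduct) | COc1cc(O[Si](C(C)C)(C(C)C)C(C)C)c2c(c1C(O[Li])(N(C)OC)/C=C/c1ccc(O[Si](C(C)C)(C(C)C)C(C)C)cc1)O[C@@H](c1ccc(O[Si](C(C)C)(C(C)C)C(C)C)cc1)C[C@@H]2C[C@H](O[Li])CCc1ccc(O[Si](C(C)C)(C(C)C)C(C)C)cc1 | intermediate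
18 | (E)-1-{(2R,4S)-4-[(2R)-2-hydroxy-4-(4-triisopropylsilyloxyphenyl)butyl]-7-methoxy-5-(triisopropylsilyloxy)-2-[4-(triisopropylsilyloxy)phenyl]chroman-8-yl}-3-[4-(triisopropylsilyloxy)phenyl]prop-2-en-1-one | COc1cc(O[Si](C(C)C)(C(C)C)C(C)C)c2c(c1C(=O)/C=C/c1ccc(O[Si](C(C)C)(C(C)C)C(C)C)cc1)O[C@@H](c1ccc(O[Si](C(C)C)(C(C)C)C(C)C)cc1)C[C@@H]2C[C@H](O)CCc1ccc(O[Si](C(C)C)(C(C)C)C(C)C)cc1 | intermediate
19 | (E)-1-{(2R,4S)-5-hydroxy-4-[(2R)-2-hydroxy-4-(4-hydroxyphenyl)butyl]-2-(4-hydroxyphenyl)-7-methoxychroman-8-yl}-3-(4-hydroxyphenyl)prop-2-en-1-one (CNP0102599.2) | COc1cc(O)c2c(c1C(=O)/C=C/c1ccc(O)cc1)O[C@@H](c1ccc(O)cc1)C[C@@H]2C[C@H](O)CCc1ccc(O)cc1 | target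

**Step count.** Total step count: 12. Longest linear sequence: 9 steps (steps 1, 2, 3, 4, 6, 7, 8, 11, 12); steps 5, 9 and 10 prepare the two coupling partners.

**Steps most likely to fail**

Step 11. Deprotonation may not discriminate cleanly between C8 and C6, removal of the benzylic C2 hydrogen may compete and lead to rearrangement of the benzylic ether, or the aryllithium may add to the amide in a conjugate sense. The fallback sets out from 12 and returns at 18. Electrophilic bromination with NBS (MeCN, 0 °C), in which the C5 silyl ether shields C6 sterically, should give the 8-bromide F1. Bromine–lithium exchange with t-BuLi at −78 °C (one equivalent is first consumed by the hydroxyl group) generates the aryllithium at a temperature at which ether deprotonation does not compete. Addition to (E)-3-[4-(triisopropylsilyloxy)phenyl]prop-2-enal F2, obtained from 15 with i-Bu2AlH at −78 °C, should give the doubly activated carbinol F3 as a mixture of carbinol epimers. MnO2 in CH2Cl2 should oxidise only this benzylic and allylic carbinol, leaving the isolated secondary alcohol untouched, to give 18.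

Step 6. After ionisation the cation may lose a C3 proton to a flav-3-ene, the nucleophile may attack both faces, or the acid may oligomerise the dienol ether through Mukaiyama–Michael addition to the enone product. The fallback sets out from 7 and returns at 10. Hosomi–Sakurai allylation (allyltrimethylsilane, BF3·OEt2, CH2Cl2, −78 °C), the most robust carbon substitution at C4 of flavan-4-ols, should give the 2,4-trans 4-allylflavan F4. Wacker oxidation (PdCl2, CuCl, O2, DMF–H2O) should convert it into the methyl ketone F5. Its kinetic lithium enolate (LDA, THF, −78 °C) is added to 4-(triisopropylsilyloxy)benzaldehyde F6 (from 4-hydroxybenzaldehyde, TIPSCl and imidazole) to give the aldol F7. Dehydration of F7 (MsCl, Et3N, then DBU) should give enone 10.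

Step 2. Insertion of the hydrogen-bonded 5-hydroxychromone may be slow, the electron-rich boronic acid may protodeboronate, or facial selectivity may be poor. The fallback sets out from 1 and returns at 7. Claisen–Schmidt condensation of 1 with 4-hydroxybenzaldehyde (KOH, EtOH) should give the chalcone F8, which cyclises (NaOAc, EtOH, reflux) to the racemic flavanone F9. Silylation as in step 3 gives the racemic bis-silyl flavanone F10. Noyori transfer hydrogenation with RuCl(p-cymene)[(R,R)-TsDPEN] (HCO2H–Et3N, EtOAc, rt), run as a kinetic resolution to about half conversion, should reduce the 2R enantiomer to the cis alcohol 7 and leave the 2S ketone behind. This costs half of the material.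

**Further compounds**

F1 | step 11 | (2R)-1-{(2R,4S)-8-bromo-7-methoxy-5-(triisopropylsilyloxy)-2-[4-(triisopropylsilyloxy)phenyl]chroman-4-yl}-4-[4-(triisopropylsilyloxy)phenyl]butan-2-ol | COc1cc(O[Si](C(C)C)(C(C)C)C(C)C)c2c(c1Br)O[C@@H](c1ccc(O[Si](C(C)C)(C(C)C)C(C)C)cc1)C[C@@H]2C[C@H](O)CCc1ccc(O[Si](C(C)C)(C(C)C)C(C)C)cc1
F2 | step 11 | (E)-3-[4-(triisopropylsilyloxy)phenyl]prop-2-enal | O=C/C=C/c1ccc(O[Si](C(C)C)(C(C)C)C(C)C)cc1
F3 | step 11 | (E)-1-{(2R,4S)-4-[(2R)-2-hydroxy-4-(4-triisopropylsilyloxyphenyl)butyl]-7-methoxy-5-(triisopropylsilyloxy)-2-[4-(triisopropylsilyloxy)phenyl]chroman-8-yl}-3-[4-(triisopropylsilyloxy)phenyl]prop-2-en-1-ol (carbinol epimers) | COc1cc(O[Si](C(C)C)(C(C)C)C(C)C)c2c(c1C(O)/C=C/c1ccc(O[Si](C(C)C)(C(C)C)C(C)C)cc1)O[C@@H](c1ccc(O[Si](C(C)C)(C(C)C)C(C)C)cc1)C[C@@H]2C[C@H](O)CCc1ccc(O[Si](C(C)C)(C(C)C)C(C)C)cc1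
F4 | step 6 | (2R,4S)-7-methoxy-4-(prop-2-en-1-yl)-5-(triisopropylsilyloxy)-2-[4-(triisopropylsilyloxy)phenyl]chromane | COc1cc(O[Si](C(C)C)(C(C)C)C(C)C)c2c(c1)O[C@@H](c1ccc(O[Si](C(C)C)(C(C)C)C(C)C)cc1)C[C@@H]2CC=C
F5 | step 6 | 1-{(2R,4R)-7-methoxy-5-(triisopropylsilyloxy)-2-[4-(triisopropylsilyloxy)phenyl]chroman-4-yl}propan-2-one | COc1cc(O[Si](C(C)C)(C(C)C)C(C)C)c2c(c1)O[C@@H](c1ccc(O[Si](C(C)C)(C(C)C)C(C)C)cc1)C[C@@H]2CC(C)=O
F6 | step 6 | 4-(triisopropylsilyloxy)benzaldehyde | O=Cc1ccc(O[Si](C(C)C)(C(C)C)C(C)C)cc1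
F7 | step 6 | 4-hydroxy-1-{(2R,4R)-7-methoxy-5-(triisopropylsilyloxy)-2-[4-(triisopropylsilyloxy)phenyl]chroman-4-yl}-4-[4-(triisopropylsilyloxy)phenyl]butan-2-one (carbinol epimers) | COc1cc(O[Si](C(C)C)(C(C)C)C(C)C)c2c(c1)O[C@@H](c1ccc(O[Si](C(C)C)(C(C)C)C(C)C)cc1)C[C@@H]2CC(=O)CC(O)c1ccc(O[Si](C(C)C)(C(C)C)C(C)C)cc1
F8 | step 2 | (E)-1-(2,6-dihydroxy-4-methoxyphenyl)-3-(4-hydroxyphenyl)prop-2-en-1-one | COc1cc(O)c(C(=O)/C=C/c2ccc(O)cc2)c(O)c1
F9 | step 2 | racemic 5-hydroxy-2-(4-hydroxyphenyl)-7-methoxychroman-4-one | COc1cc(O)c2c(c1)OC(c1ccc(O)cc1)CC2=O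
F10 | step 2 | racemic 7-methoxy-5-(triisopropylsilyloxy)-2-[4-(triisopropylsilyloxy)phenyl]chroman-4-one | COc1cc(O[Si](C(C)C)(C(C)C)C(C)C)c2c(c1)OC(c1ccc(O[Si](C(C)C)(C(C)C)C(C)C)cc1)CC2=O
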